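**Assumption:** the target SMILES has no stereocentre and no stereogenic double bond. Lehualide K is therefore achiral and the "single enantiomer" requirement does not apply. The sp3 centres in 3 and 5 are transient and are erased when the pyrone forms.

## Retrosynthetic overview
1. Cut the S–S bond. The C2-symmetric disulfide comes from oxidative dimerisation of the thiol released from monomeric thioacetate 10.
2. Cut the C–S bond. It comes from anti-Markovnikov radical thiol-ene addition of AcSH to the terminal alkene of pyrone 8.
3. Cut the O4–CH3 bond. It comes from regioselective O-methylation of 4-hydroxy-2-pyrone 6.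
4. Open the pyrone, the only ring type. It is built once, at the monomer stage and before sulfur is introduced, by lactonisation of 3,5-diketo ester 5. The second ring arrives through the dimerisation.
5. Diketo ester 5 comes from γ-acylation of the dianion of α-methoxy-β-keto ester 3 with methyl undec-10-enoate 4. Keto ester 3 comes from a crossed Claisen of methyl methoxyacetate 1 with propionyl chloride 2.

## Route

**Step 1**
Reactants: 1 methyl methoxyacetate; 2 propionyl chloride
Product: 3 methyl 2-methoxy-3-oxopentanoate (racemic, enolisable)
Conditions: 1 (2.1 equiv), LDA (2.0 equiv), THF, −78 °C; then 2 (1.0 equiv), −78 °C, 1 h; AcOH/aq NH4Cl quench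
Reagents that add atoms: propionyl chloride (2), CCC(=O)Cl
Why: This is a crossed Claisen C-acylation of the chelated lithium enolate, and the second equivalent of enolate deprotonates the more acidic β-keto ester product so it is not acylated again.

**Step 2**
Reactants: 3 methyl 2-methoxy-3-oxopentanoate; 4 methyl undec-10-enoate
Product: 5 methyl 2-methoxy-4-methyl-3,5-dioxopentadec-14-enoate (keto/enol and diastereomer mixture, used crude)
Conditions: 3 (2.0 equiv), LDA (4.1 equiv), THF, −78 → 0 °C; then 4 (1.0 equiv), −78 → 0 °C; 1 M HCl quench
Reagents that add atoms: methyl undec-10-enoate (4), C=CCCCCCCCCC(=O)OC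
Why: In this Huckin–Weiler dianion acylation the 1,3-dianion reacts only at its more nucleophilic γ-carbon (C4) with the ester, the excess dianion absorbs the acidic proton of the tricarbonyl product, and the isolated alkene is inert.

**Step 3**
Reactants: 5 methyl 2-methoxy-4-methyl-3,5-dioxopentadec-14-enoate
Product: 6 6-(dec-9-en-1-yl)-4-hydroxy-3-methoxy-5-methyl-2H-pyran-2-one
Conditions: DBU (2 equiv), toluene, 80 °C; 1 M HCl work-up
Reagents that add atoms: none
Why: In this base-mediated lactonisation the C5 enolate oxygen attacks the methyl ester (6-exo-trig, loss of MeOH) to give the conjugated 4-hydroxy-2-pyrone, which removes both sp3 centres.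

**Step 4**
Reactants: 6 6-(dec-9-en-1-yl)-4-hydroxy-3-methoxy-5-methyl-2H-pyran-2-one; 7 dimethyl sulfate
Product: 8 6-(dec-9-en-1-yl)-3,4-dimethoxy-5-methyl-2H-pyran-2-one
Conditions: Me2SO4 (1.5 equiv), K2CO3 (2 equiv), acetone, reflux; chromatography removes any more polar γ-pyrone isomer
Reagents that add atoms: dimethyl sulfate (7), COS(=O)(=O)OC
Why: O-alkylation of the fully formed potassium pyronate with a hard methylating agent occurs mainly at O4 and gives the 4-methoxy-α-pyrone rather than the 2-methoxy-γ-pyrone.

**Step 5**
Reactants: 8 6-(dec-9-en-1-yl)-3,4-dimethoxy-5-methyl-2H-pyran-2-one; 9 thioacetic acid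
Product: 10 S-[10-(3,4-dimethoxy-5-methyl-2-oxo-2H-pyran-6-yl)decyl] ethanethioate
Conditions: AcSH (3 equiv), AIBN (0.1 equiv), degassed toluene, 80 °C
Reagents that add atoms: thioacetic acid (9), CC(=O)S
Why: In this radical thiol-ene (anti-Markovnikov hydrothiolation) the acetylthiyl radical adds to the unhindered terminal CH2, and addition to the tetrasubstituted pyrone double bonds is hindered and reversible, so they are left untouched.

**Step 6**
Reactants: 10 S-[10-(3,4-dimethoxy-5-methyl-2-oxo-2H-pyran-6-yl)decyl] ethanethioate (2 molecules)
Product: 11 lehualide K, bis[10-(3,4-dimethoxy-5-methyl-2-oxo-2H-pyran-6-yl)decyl] disulfide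
Conditions: K2CO3 (1.2 equiv), degassed MeOH, 0 °C → rt, 30 min; then I2 (0.55 equiv) in MeOH until the yellow colour persists; aq Na2S2O3
Reagents that add atoms: none
Why: Fast thioester methanolysis is followed by iodine oxidative coupling of the thiolate to the symmetrical disulfide, and the pyrone survives because it is fully substituted (no iodination site) and any methoxide exchange at C4 in MeOH is degenerate.

## Compound list
| No. | Name | SMILES | Role |
|---|---|---|---|
| 1 | methyl methoxyacetate | COCC(=O)OC | starting material |
| 2 | propionyl chloride | CCC(=O)Cl | starting material |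
| 3 | methyl 2-methoxy-3-oxopentanoate (racemic) | CCC(=O)C(OC)C(=O)OC | intermediate |
| 4 | methyl undec-10-enoate | C=CCCCCCCCCC(=O)OC | starting material |
| 5 | methyl 2-methoxy-4-methyl-3,5-dioxopentadec-14-enoate | COC(=O)C(OC)C(=O)C(C)C(=O)CCCCCCCCC=C | intermediate |
| 6 | 6-(dec-9-en-1-yl)-4-hydroxy-3-methoxy-5-methyl-2H-pyran-2-one | C=CCCCCCCCCc1oc(=O)c(OC)c(O)c1C | intermediate |
| 7 | dimethyl sulfate | COS(=O)(=O)OC | starting material (reagent) |
| 8 | 6-(dec-9-en-1-yl)-3,4-dimethoxy-5-methyl-2H-pyran-2-one | C=CCCCCCCCCc1oc(=O)c(OC)c(OC)c1C | intermediate |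
| 9 | thioacetic acid | CC(=O)S | starting material (reagent) |
| 10 | S-[10-(3,4-dimethoxy-5-methyl-2-oxo-2H-pyran-6-yl)decyl] ethanethioate | CC(=O)SCCCCCCCCCCc1oc(=O)c(OC)c(OC)c1C | intermediate |
| 11 | lehualide K (C36H58O8S2, achiral) | COc1c(C)c(CCCCCCCCCCSSCCCCCCCCCCc2oc(=O)c(OC)c(OC)c2C)oc(=O)c1OC | target |

## Summary
**Total step count:** 6

**Longest linear sequence:** 6 steps (1 → 3 → 5 → 6 → 8 → 10 → 11)

**Three steps most likely to fail, each with a fallback:**
1. **Step 2, dianion acylation with an enolisable ester.** The risks are proton transfer and low conversion with a γ-branched dianion. Fallback: replace the acylation with an aldol and an oxidation. Add the same dianion to commercial undec-10-enal, then oxidise the δ-hydroxy-β-keto ester to 5 with Dess–Martin periodinane (one extra step).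
2. **Step 4, O4 versus O2 methylation (α- versus γ-pyrone).** Fallback: invert the polarity. Sulfonylate O4 of 6 (TsCl or Tf2O with Et3N) to the 4-sulfonyloxy-2-pyrone, then introduce the methoxy group by addition–elimination with NaOMe/MeOH. This can only give the 4-methoxy-α-pyrone.
3. **Step 1, crossed Claisen of the methoxyacetate enolate.** The risks are self-condensation and O- or di-acylation. Fallback: start from commercial methyl 3-oxopentanoate. Carry out diazo transfer (p-ABSA, Et3N), then Rh2(OAc)4-catalysed carbenoid O–H insertion into MeOH, which installs the 2-methoxy group and gives 3 (one extra step).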